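**Retrosynthetic overview**
1. The target comes from its catechol bis(allyl) ether by a neutral Pd-catalysed deallylation as the last step.
2. The key cut breaks two bonds of the cyclohexanone ring at once, C5–C6 and C1–C8. This gives an aromatic 3,5-digeranyl acylphloroglucinol and a chiral C10 "prenyl-plus-prenyl" 1,3-dielectrophile (primary triflate, tertiary silyl ether). In one flask, SN2 dearomatisation is followed by capture at C1 of the same C8 tertiary cation that the biosynthesis uses.
3. The digeranyl acylphloroglucinol comes from phloroglucinol and a 3,4-dioxygenated benzonitrile (Hoesch), then twofold C-geranylation, which mimics aromatic prenyl transfer.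
4. The C10 unit comes from prenol (Sharpless epoxidation sets C7) and prenyl Grignard (Cu-catalysed epoxide opening with inversion).
5. Ring order: phloroglucinol ring (bought), then dearomatised cyclohexadienone, then ring C5–C6–C7–C8–C1–C9, which completes the bicyclo[3.3.1]nonane.

Assumption: the enolised β-triketone equilibrates between its enol tautomers, so the tautomer of the given SMILES is drawn. Numbering is bicyclo[3.3.1]nonane, with C1 next to C8 (CMe2), C5 next to C6 (CH2), and C9 the bridging ketone.

**Step 1**
Reactants: 1 3,4-dihydroxybenzonitrile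
Product: 2 3,4-bis(allyloxy)benzonitrile
Conditions: allyl bromide (2.3 equiv), K2CO3, acetone, reflux
Reagents that add atoms: allyl bromide, C=CCBr
Why: Williamson ether synthesis caps both acidic catechol OH groups as allyl ethers, which tolerate HCl/ZnCl2, aqueous KOH, LiN(SiMe3)2 and TMSOTf and leave at the end under neutral zerovalent-palladium catalysis.

**Step 2**
Reactants: 2 3,4-bis(allyloxy)benzonitrile; 3 phloroglucinol
Product: 5 [3,4-bis(allyloxy)phenyl](2,4,6-trihydroxyphenyl)methanone, via ketiminium chloride 4 (not isolated)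
Conditions: ZnCl2, HCl (g), Et2O, 0 °C; then H2O, reflux
Reagents that add atoms: water, O
Why: In the Hoesch acylation the HCl/ZnCl2-activated nitrile attacks the very electron-rich, symmetric phloroglucinol only once because the ketiminium salt deactivates the ring, and hydrolysis gives the benzophenone-type acylphloroglucinol that the polyketide pathway also delivers.

**Step 3**
Reactants: 5 [3,4-bis(allyloxy)phenyl](2,4,6-trihydroxyphenyl)methanone; 6 geranyl bromide (2.1 equiv)
Product: 7 [3,4-bis(allyloxy)phenyl]{3,5-bis[(2E)-3,7-dimethylocta-2,6-dienyl]-2,4,6-trihydroxyphenyl}methanone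
Conditions: KOH (3 equiv), H2O, 0 °C → rt; then dilute HCl
Reagents that add atoms: none
Why: This is C-alkylation of the ambident acylphloroglucinolate in water, the laboratory counterpart of aromatic prenyl transfer, in which hydrogen-bonded oxygens are masked so the two free ring carbons attack the soft allylic bromide by SN2 with the E geometry kept.

**Step 4**
Reactants: 8 prenol (3-methylbut-2-en-1-ol)
Product: 9 (S)-(3,3-dimethyloxiran-2-yl)methanol
Conditions: Ti(OiPr)4 (5 mol %), L-(+)-DIPT (6 mol %), t-BuOOH, 4 Å MS, CH2Cl2, −25 °C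
Reagents that add atoms: tert-butyl hydroperoxide, CC(C)(C)OO
Why: In the catalytic Sharpless asymmetric epoxidation L-(+)-tartrate delivers oxygen to the alkene face that gives the (S)-epoxide (about 93–95% ee), and this is the only source of absolute configuration in the route.

**Step 5**
Reactants: 9 (S)-(3,3-dimethyloxiran-2-yl)methanol; 10 prenyl chloride
Product: 12 (R)-3-methyl-2-(3-methylbut-2-enyl)butane-1,3-diol, via prenylmagnesium chloride 11 (not isolated)
Conditions: 10, Mg, THF, −10 °C; separately 9, MeMgCl (1.0 equiv), THF, −40 °C; combine (1.5 equiv of 11), CuI (10 mol %), −40 → 0 °C; aq NH4Cl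
Reagents that add atoms: none
Why: In this copper-catalysed SN2 opening of a 2,3-epoxy alcohol the organocopper attacks the secondary C2 rather than the fully substituted C3, couples through the unhindered α-terminus of the prenyl unit and inverts C2, so (S)-9 gives the (R)-1,3-diol that carries the future C7.

**Step 6**
Reactants: 12 (R)-3-methyl-2-(3-methylbut-2-enyl)butane-1,3-diol
Product: 14 (R)-5-methyl-2-[2-(triethylsilyloxy)propan-2-yl]hex-4-enyl trifluoromethanesulfonate, via hydroxy triflate 13 (not isolated)
Conditions: Tf2O (1.05 equiv), 2,6-lutidine (3 equiv), CH2Cl2, −78 °C; then TESOTf (1.2 equiv), −78 → 0 °C; short silica plug, use at once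
Reagents that add atoms: triflic anhydride, O=S(=O)(OS(=O)(=O)C(F)(F)F)C(F)(F)F; triethylsilyl triflate, CC[Si](CC)(CC)OS(=O)(=O)C(F)(F)F
Why: In this one-flask selective sulfonylation/silylation Tf2O at −78 °C takes only the primary OH and TESOTf then caps the tertiary OH, giving a 1,3-dielectrophile (SN2 site at the future C6, latent SN1 site at the future C8) without touching the stereocentre.

**Step 7 (key step)**
Reactants: 7 [3,4-bis(allyloxy)phenyl]{3,5-bis[(2E)-3,7-dimethylocta-2,6-dienyl]-2,4,6-trihydroxyphenyl}methanone; 14 (R)-5-methyl-2-[2-(triethylsilyloxy)propan-2-yl]hex-4-enyl trifluoromethanesulfonate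
Product: 18 (1S,5S,7R)-3-[3,4-bis(allyloxy)benzoyl]-1,5-bis[(2E)-3,7-dimethylocta-2,6-dienyl]-4-hydroxy-8,8-dimethyl-7-(3-methylbut-2-enyl)bicyclo[3.3.1]non-3-ene-2,9-dione, via dearomatised dienone 15 (not isolated), via bis-TMS dienol ether 16 (not isolated), via bicyclic TMS enol ether 17 (not isolated)
Conditions: LiN(SiMe3)2 (3.0 equiv), PhMe–THF 10:1, 0 °C; 14 (1.3 equiv), 0 °C → rt; evaporate; TMSOTf (3.0 equiv), 2,6-di-tert-butyl-4-methylpyridine (0.5 equiv), CH2Cl2, −78 °C → rt; aq NaHCO3; SiO2
Reagents that add atoms: none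
Why: Proposed new method: this is a one-flask dearomative (3+3) annulation in which (a) the trilithium phenolate of 7 is C-alkylated at a geranyl-bearing carbon by the primary triflate (alkylative dearomatisation, with tight Li–O pairing in toluene favouring C over O), (b) TMSOTf silylates both enolates and then ionises the tertiary O–TES group, as it does tert-butyl ethers and esters, to the same C8 tertiary cation that prenyl transfer to the C5 prenyl group creates in the biosynthesis, and (c) the C1=C9 silyl enol ether traps that cation on carbon; the closest known reaction types are the Lewis-acid α-tert-alkylation of silyl enol ethers (Reetz alkylation, which builds adjacent quaternary carbons) and the proton-induced cyclisation of dearomatised acylphloroglucinols; the medium is aprotic and proton-scavenged, so the trisubstituted prenyl and geranyl alkenes are neither protonated nor closed to pyrans, and closure on O4 is reversible under TMSOTf whereas C–C closure is not; C7 comes unchanged from 14, the alkylation is not face-selective at C5 (about 1:1), and the three-atom tether reaches C1 only on its own face so C1 follows C5; only the (6R)-epimer 15 closes through a chair with equatorial prenyl to the 7-exo product 18, and the 7-endo isomer from the other epimer is removed on silica.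

**Step 8**
Reactants: 18 (1S,5S,7R)-bis(allyl) ether
Product: 19 CNP0178719.1, (1S,5S,7R)-3-(3,4-dihydroxybenzoyl)-1,5-bis[(2E)-3,7-dimethylocta-2,6-dienyl]-4-hydroxy-8,8-dimethyl-7-(3-methylbut-2-enyl)bicyclo[3.3.1]non-3-ene-2,9-dione
Conditions: Pd(PPh3)4 (5 mol %), morpholine (10 equiv), degassed THF, rt; pH 4 citrate buffer; preparative HPLC (chiral phase, removes the residual enantiomer)
Reagents that add atoms: none
Why: In this Tsuji–Trost-type deallylation zerovalent palladium ionises only the two aryl allyl ethers to π-allyl complexes that morpholine captures irreversibly, while the unactivated prenyl and geranyl alkenes, the enolised triketone and all three stereocentres stay untouched.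

**Compound list**
1 | 3,4-dihydroxybenzonitrile | N#Cc1ccc(O)c(O)c1 | starting material
2 | 3,4-bis(allyloxy)benzonitrile | N#Cc1ccc(OCC=C)c(OCC=C)c1 | intermediate
3 | phloroglucinol | Oc1cc(O)cc(O)c1 | starting material
4 | [3,4-bis(allyloxy)phenyl](2,4,6-trihydroxyphenyl)methaniminium chloride | [Cl-].[NH2+]=C(c1ccc(OCC=C)c(OCC=C)c1)c1c(O)cc(O)cc1O | intermediate
5 | [3,4-bis(allyloxy)phenyl](2,4,6-trihydroxyphenyl)methanone | O=C(c1ccc(OCC=C)c(OCC=C)c1)c1c(O)cc(O)cc1O | intermediate
6 | geranyl bromide, (E) | CC(C)=CCC/C(C)=C/CBr | starting material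
7 | 3,5-digeranyl benzophenone, both (E) | O=C(c1ccc(OCC=C)c(OCC=C)c1)c1c(O)c(C/C=C(\C)CCC=C(C)C)c(O)c(C/C=C(\C)CCC=C(C)C)c1O | intermediate
8 | prenol | CC(C)=CCO | starting material
9 | (S)-(3,3-dimethyloxiran-2-yl)methanol | OC[C@@H]1OC1(C)C | intermediate
10 | prenyl chloride | CC(C)=CCCl | starting material
11 | prenylmagnesium chloride | CC(C)=CC[Mg]Cl | intermediate
12 | (R)-3-methyl-2-(3-methylbut-2-enyl)butane-1,3-diol | OC[C@@H](CC=C(C)C)C(C)(C)O | intermediate
13 | (R)-2-(2-hydroxypropan-2-yl)-5-methylhex-4-enyl triflate | O=S(=O)(OC[C@@H](CC=C(C)C)C(C)(C)O)C(F)(F)F | intermediate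
14 | (R)-5-methyl-2-[2-(triethylsilyloxy)propan-2-yl]hex-4-enyl triflate | O=S(=O)(OC[C@@H](CC=C(C)C)C(C)(C)O[Si](CC)(CC)CC)C(F)(F)F | intermediate
15 | (6R)-2-[3,4-bis(allyloxy)benzoyl]-4,6-digeranyl-3,5-dihydroxy-6-{(2R)-5-methyl-2-[2-(triethylsilyloxy)propan-2-yl]hex-4-enyl}cyclohexa-2,4-dien-1-one (present in the flask as its dilithium salt, drawn neutral) | CC(C)=CCC/C(C)=C/C[C@]1(C[C@@H](CC=C(C)C)C(C)(C)O[Si](CC)(CC)CC)C(=O)C(C(=O)c2ccc(OCC=C)c(OCC=C)c2)=C(O)C(C/C=C(\C)CCC=C(C)C)=C1O | intermediate
16 | 3,5-bis(trimethylsilyl) ether of 15 | CC(C)=CCC/C(C)=C/C[C@]1(C[C@@H](CC=C(C)C)C(C)(C)O[Si](CC)(CC)CC)C(=O)C(C(=O)c2ccc(OCC=C)c(OCC=C)c2)=C(O[Si](C)(C)C)C(C/C=C(\C)CCC=C(C)C)=C1O[Si](C)(C)C | intermediate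
17 | C2 trimethylsilyl enol ether of 18 (same configuration as 18) | CC(C)=CCC/C(C)=C/C[C@]12C[C@@H](CC=C(C)C)C(C)(C)[C@](C/C=C(\C)CCC=C(C)C)(C(O[Si](C)(C)C)=C(C(=O)c3ccc(OCC=C)c(OCC=C)c3)C1=O)C2=O | intermediate
18 | (1S,5S,7R)-catechol bis(allyl) ether of the target | CC(C)=CCC/C(C)=C/C[C@]12C[C@@H](CC=C(C)C)C(C)(C)[C@](C/C=C(\C)CCC=C(C)C)(C(=O)C(C(=O)c3ccc(OCC=C)c(OCC=C)c3)=C1O)C2=O | intermediate
19 | CNP0178719.1, (1S,5S,7R) | CC(C)=CCC/C(C)=C/C[C@]12C[C@@H](CC=C(C)C)C(C)(C)[C@](C/C=C(\C)CCC=C(C)C)(C(=O)C(C(=O)c3ccc(O)c(O)c3)=C1O)C2=O | target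

**Step count**
- Total steps: 8.
- Longest linear sequence: 5 steps (1 → 2 → 3 → 7 → 8). The branch 4 → 5 → 6 → 7 → 8 is equally long.

**Steps most likely to fail**

Step 7 carries the most risk.
- The closure joins two fully substituted carbons. Loss of a proton from the C8 cation, a 1,2-hydride shift from C7, or persistent closure on O4 can all win.
- Half of the material also has the wrong C5 configuration.
- The fallback sets out from 15 and comes back at 18. The flask is quenched with aqueous citric acid after the alkylation and 15 is isolated.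
- TMSCHN2 (MeCN–MeOH, 0 °C) converts 15 into the C3 methyl enol ether of 15 F1, which blocks pyran formation.
- F1 is closed by solvolysis in neat HCO2H at rt. This is a Brønsted-acid cyclisation under thermodynamic control in which the TES ether is lost, and it gives the O-methyl bicyclic vinylogous ester F2.
- The methyl group is then removed with LiCl in DMSO at 120 °C, a temperature the aryl allyl ethers tolerate, to give 18.

Step 5 is the second risk.
- Prenyl metal reagents can couple through the γ-terminus to give a reverse-prenyl product.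
- The epoxy alkoxide can undergo Payne migration and open to a 1,2-diol.
- The fallback sets out from 10 and comes back at 12.
- (S)-4-Benzyloxazolidin-2-one is acylated (n-BuLi, 3-methylbut-2-enoyl chloride) to (S)-4-benzyl-3-(3-methylbut-2-enoyl)oxazolidin-2-one F3.
- Deconjugative Evans alkylation with NaN(SiMe3)2, 10 and NaI at −78 °C gives the α-prenylated β,γ-unsaturated imide F4. The minor diastereomer is removed on silica.
- LiBH4 releases (S)-lavandulol F5.
- Mukaiyama hydration (Co(acac)2, PhSiH3, O2, i-PrOH) hydrates the 1,1-disubstituted alkene in preference to the trisubstituted one and gives 12.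

Step 3 is the third risk.
- Mono-, O- and over-alkylated (dearomatised) products compete with the double C-geranylation.
- The fallback sets out from 5 and comes back at 7.
- The phenolate alkylation is replaced by a Friedel–Crafts allylation with geraniol on acidic Al2O3 (ClCH2CH2Cl, reflux), run in two passes.
- The first pass gives the 3-geranyl benzophenone F6, which is purified. The second pass with fresh geraniol gives 7, and no dearomatisation is possible under these conditions.

**Further compounds**
F1 | step 7 | C3 methyl enol ether of 15, (6R), side chain (2R) | CC(C)=CCC/C(C)=C/C[C@]1(C[C@@H](CC=C(C)C)C(C)(C)O[Si](CC)(CC)CC)C(=O)C(C(=O)c2ccc(OCC=C)c(OCC=C)c2)=C(OC)C(C/C=C(\C)CCC=C(C)C)=C1O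
F2 | step 7 | C2 methyl enol ether of 18 (same configuration as 18) | CC(C)=CCC/C(C)=C/C[C@]12C[C@@H](CC=C(C)C)C(C)(C)[C@](C/C=C(\C)CCC=C(C)C)(C(OC)=C(C(=O)c3ccc(OCC=C)c(OCC=C)c3)C1=O)C2=O
F3 | step 5 | (S)-4-benzyl-3-(3-methylbut-2-enoyl)oxazolidin-2-one | CC(C)=CC(=O)N1[C@@H](Cc2ccccc2)COC1=O
F4 | step 5 | (S)-4-benzyl-3-[(S)-5-methyl-2-(prop-1-en-2-yl)hex-4-enoyl]oxazolidin-2-one | C=C(C)[C@H](CC=C(C)C)C(=O)N1[C@@H](Cc2ccccc2)COC1=O
F5 | step 5 | (S)-lavandulol | OC[C@@H](CC=C(C)C)C(C)=C
F6 | step 3 | [3,4-bis(allyloxy)phenyl]{3-[(2E)-3,7-dimethylocta-2,6-dienyl]-2,4,6-trihydroxyphenyl}methanone | O=C(c1ccc(OCC=C)c(OCC=C)c1)c1c(O)cc(O)c(C/C=C(\C)CCC=C(C)C)c1O
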